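**Plan**
- Retrosynthesis: after the acetonide and the MOM acetal, the first skeletal cuts are the two O–C(aryl) bonds. They hold identical 4-allylphenyl groups on O–C5 of the benzodioxane and on O–C3' of the pendant ring.
- Enabling feature: both oxygens are outer oxygens of 1,2,3-trioxygenated benzene rings. With O1/O4 in the dioxane ring and O4'/O5' in an acetonide, C5–OH and C3'–OH are the only free hydroxyls. Each is flanked by one ether oxygen and one C–H, so one reagent can arylate both.
- Further cuts: O4–C3 (Mitsunobu closure), O1–C2 (benzylic epoxide opening), CH2–O(magnolol) (Mitsunobu), the epoxide oxygen, and the cinnamate C=C (Wittig).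
- Forward order: pendant-ring aldehyde, epoxy alcohol, magnolol ether, allylpyrogallol ether, 1,4-dioxane ring (the only skeletal ring built), two diaryl ethers, deprotection.
- Stereochemistry: Sharpless epoxidation with D-(−)-diisopropyl tartrate sets a (2R,3R)-trans-epoxide. One SN2 inversion at each epoxide carbon (steps 10 and 12) turns it into the (2S,3S)-trans-benzodioxane.

Key step: step 15

Assumption: the carbon of the cyclic orthoformate that masks the allylpyrogallol is a stereocentre of no consequence; the compounds holding it are carried as epimer mixtures, their SMILES leave it open, and it is lost on hydrolysis.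

Step 1
Reactants: 1 3,4,5-trihydroxybenzaldehyde
Product: 2 7-hydroxy-2,2-dimethyl-1,3-benzodioxole-5-carbaldehyde
Conditions: Me2C(OMe)2, p-TsOH (cat.), toluene, reflux (MeOH removed over 4 Å MS); aq. work-up
Reagents that add atoms: 2,2-dimethoxypropane, COC(C)(C)OC
Why: Acid-catalysed transketalisation closes the five-membered catechol acetonide over two neighbouring hydroxyls, and because the ring is symmetric either pair gives the same compound and leaves exactly one outer hydroxyl free.

Step 2
Reactants: 2 7-hydroxy-2,2-dimethyl-1,3-benzodioxole-5-carbaldehyde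
Product: 3 7-allyloxy-2,2-dimethyl-1,3-benzodioxole-5-carbaldehyde
Conditions: allyl bromide, K2CO3, DMF, rt
Reagents that add atoms: allyl bromide, C=CCBr
Why: Williamson etherification of the only free phenol installs an allyl ether that withstands hydride, titanium/peroxide, Mitsunobu and carbonate conditions and can later be removed by zerovalent palladium without touching C-allyl groups.

Step 3
Reactants: 3 7-allyloxy-2,2-dimethyl-1,3-benzodioxole-5-carbaldehyde
Product: 4 ethyl (E)-3-(7-allyloxy-2,2-dimethyl-1,3-benzodioxol-5-yl)acrylate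
Conditions: Ph3P=CHCO2Et, toluene, 80 °C
Reagents that add atoms: ethyl (triphenylphosphoranylidene)acetate, CCOC(=O)C=P(c1ccccc1)(c1ccccc1)c1ccccc1
Why: Wittig olefination of an aromatic aldehyde with a stabilised ylide is reliably E-selective and needs no added base.

Step 4
Reactants: 4 ethyl (E)-3-(7-allyloxy-2,2-dimethyl-1,3-benzodioxol-5-yl)acrylate
Product: 5 (E)-3-(7-allyloxy-2,2-dimethyl-1,3-benzodioxol-5-yl)prop-2-en-1-ol
Conditions: iBu2AlH (2.5 equiv), CH2Cl2, −78 °C; aq. potassium sodium tartrate
Reagents that add atoms: none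
Why: 1,2-Reduction of the α,β-unsaturated ester by two hydride equivalents of iBu2AlH gives the allylic alcohol without touching the ketal or the allyl ether.

Step 5
Reactants: 5 (E)-3-(7-allyloxy-2,2-dimethyl-1,3-benzodioxol-5-yl)prop-2-en-1-ol
Product: 6 [(2R,3R)-3-(7-allyloxy-2,2-dimethyl-1,3-benzodioxol-5-yl)oxiran-2-yl]methanol
Conditions: Ti(OiPr)4 (10 mol %), D-(−)-diisopropyl tartrate (12 mol %), t-BuOOH (decane), 4 Å MS, CH2Cl2, −25 °C; NaOH/brine work-up
Reagents that add atoms: tert-butyl hydroperoxide, CC(C)(C)OO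
Why: Sharpless asymmetric epoxidation: allylic alkoxide and peroxide bind the same titanium tartrate centre, so only the cinnamyl double bond reacts, and the D-(−)-tartrate directs oxygen to the face that gives the (2R,3R)-epoxide, as established for (E)-cinnamyl alcohols, while catalytic titanium, sieves and a basic work-up protect the electron-rich benzylic epoxide.

Step 6
Reactants: 7 magnolol (5,5'-diallylbiphenyl-2,2'-diol)
Product: 8 5,5'-diallyl-2'-(methoxymethoxy)biphenyl-2-ol (mono-MOM magnolol)
Conditions: MOMCl (1.0 equiv), iPr2NEt, CH2Cl2, 0 °C → rt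
Reagents that add atoms: chloromethyl methyl ether, COCCl
Why: Base-mediated O-alkylation with one equivalent of MOMCl favours the mono-ether because the first phenol of a 2,2'-biphenol is the more acidic one (its anion is hydrogen-bonded to the neighbouring OH), and unreacted 7 and the bis-ether are separable.

Step 7
Reactants: 6 [(2R,3R)-3-(7-allyloxy-2,2-dimethyl-1,3-benzodioxol-5-yl)oxiran-2-yl]methanol; 8 mono-MOM magnolol
Product: 9 (2R,3R)-2-{[5,5'-diallyl-2'-(methoxymethoxy)biphenyl-2-yl]oxymethyl}-3-(7-allyloxy-2,2-dimethyl-1,3-benzodioxol-5-yl)oxirane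
Conditions: PPh3, DIAD, THF, 0 °C → rt
Reagents that add atoms: none
Why: Mitsunobu etherification activates only the primary C–OH bond, so the aryl ether forms at CH2, both epoxide stereocentres stay untouched and a later Payne rearrangement is ruled out.

Step 8
Reactants: 10 4-allyl-2,6-dimethoxyphenol
Product: 11 5-allylbenzene-1,2,3-triol (5-allylpyrogallol)
Conditions: BBr3 (3.5 equiv), CH2Cl2, −78 → 0 °C; ice-water
Reagents that add atoms: none
Why: Lewis-acid cleavage of aryl methyl ethers by BBr3 at low temperature, a method compatible with allylarenes, frees the symmetric pyrogallol.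

Step 9
Reactants: 11 5-allylbenzene-1,2,3-triol
Product: 12 6-allyl-2-ethoxy-1,3-benzodioxol-4-ol
Conditions: HC(OEt)3, sulfonic acid resin (Amberlyst 15, cat.), toluene, reflux (EtOH distilled off)
Reagents that add atoms: triethyl orthoformate, CCOC(OCC)OCC
Why: Acid-catalysed orthoester exchange ties the middle oxygen and one outer oxygen into a cyclic orthoformate, a known way to leave a single outer hydroxyl of a pyrogallol free, and symmetry again makes both choices identical.

Step 10
Reactants: 9 the (2R,3R)-glycidyl aryl ether; 12 6-allyl-2-ethoxy-1,3-benzodioxol-4-ol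
Product: 13 (1S,2R)-1-(7-allyloxy-2,2-dimethyl-1,3-benzodioxol-5-yl)-1-[(6-allyl-2-ethoxy-1,3-benzodioxol-4-yl)oxy]-3-{[5,5'-diallyl-2'-(methoxymethoxy)biphenyl-2-yl]oxy}propan-2-ol
Conditions: 12 (1.5 equiv), Cs2CO3 (20 mol %), DMF, 80 °C, argon
Reagents that add atoms: none
Why: Base-catalysed SN2 opening of a trans-3-arylglycidyl ether by a phenoxide occurs at the benzylic carbon, which the aryl group activates while the adjacent CH2OAr deactivates the other carbon, and it proceeds with inversion, setting C1 as S while the carbinol carbon keeps its R configuration.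

Step 11
Reactants: 13 the (1S,2R)-orthoformate alcohol
Product: 15 5-allyl-3-{(1S,2R)-1-(7-allyloxy-2,2-dimethyl-1,3-benzodioxol-5-yl)-3-{[5,5'-diallyl-2'-(methoxymethoxy)biphenyl-2-yl]oxy}-2-hydroxypropoxy}benzene-1,2-diol, via outer-oxygen monoformate 14 (not isolated)
Conditions: 0.1 M aq. HCl–THF, rt; aq. NaHCO3 work-up, argon
Reagents that add atoms: none
Why: Orthoester hydrolysis: a cyclic orthoformate is cleaved at far lower acidity than a catechol acetonide or an aryl MOM ether, so dilute acid gives formate 14 and the hydrogencarbonate wash cleaves this labile aryl formate to the catechol.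

Step 12
Reactants: 15 the (1S,2R)-catechol alcohol
Product: 16 (2S,3S)-7-allyl-2-(7-allyloxy-2,2-dimethyl-1,3-benzodioxol-5-yl)-3-{[5,5'-diallyl-2'-(methoxymethoxy)biphenyl-2-yl]oxymethyl}-2,3-dihydro-1,4-benzodioxin-5-ol
Conditions: PPh3, DIAD, THF (0.01 M), 0 °C → rt
Reagents that add atoms: none
Why: Intramolecular Mitsunobu etherification: the secondary alcohol is activated as its oxyphosphonium salt and displaced by the neighbouring middle phenol in a 6-exo-tet SN2 closure with inversion (R to S), giving the trans-dioxane, while the outer hydroxyl would have to bridge the ring meta and therefore stays free.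

Step 13
Reactants: 16 the (2S,3S)-benzodioxane allyl ether
Product: 17 (2S,3S)-7-allyl-3-{[5,5'-diallyl-2'-(methoxymethoxy)biphenyl-2-yl]oxymethyl}-2-(7-hydroxy-2,2-dimethyl-1,3-benzodioxol-5-yl)-2,3-dihydro-1,4-benzodioxin-5-ol (core bis-phenol)
Conditions: Pd(PPh3)4 (5 mol %), morpholine, THF, rt
Reagents that add atoms: none
Why: Tsuji–Trost-type deallylation: zerovalent palladium ionises only the O-allyl group, whose phenoxide is a leaving group, and morpholine traps the π-allyl complex, whereas the C-allyl groups have no leaving group.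

Step 14
Reactants: 18 1-allyl-4-bromobenzene
Product: 21 4-allylphenylboronic acid, via 4-allylphenylmagnesium bromide 19 (not isolated), via dimethyl 4-allylphenylboronate 20 (not isolated)
Conditions: Mg, THF, 40 °C; B(OMe)3, −78 °C → rt; 1 M aq. HCl
Reagents that add atoms: trimethyl borate, COB(OC)OC; water, O; magnesium, [Mg] (held only in 19)
Why: Grignard formation followed by borylation with a trialkyl borate and acidic hydrolysis is the standard route to arylboronic acids and leaves the remote allyl group alone.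

Step 15
Reactants: 17 core bis-phenol; 21 4-allylphenylboronic acid
Product: 24 acetonide MOM ether of magnolianin, via C5 mono-aryl ether 22 (not isolated), via C3' mono-aryl ether 23 (not isolated)
Conditions: 21 (5 equiv), Cu(OAc)2 (3 equiv), pyridine (10 equiv), 4 Å MS, CH2Cl2, dry air, rt
Reagents that add atoms: none
Why: This is the Chan–Lam oxidative O-arylation of phenols, applied to two hydroxyls of one substrate in a single flask. Boronic acid 21 transfers its aryl group to divalent copper, the phenoxide of 17 (freed by pyridine) binds the same metal, one-electron oxidation by further Cu(OAc)2 or by oxygen gives an aryl phenoxide complex of trivalent copper, and reductive elimination forms the O–C(aryl) bond; the sequence then repeats on 22 or 23. No ring is closed and no stereocentre is created, and at room temperature with pyridine as the only base C2, C3, the benzylic C2–O1 bond and all allyl groups should pass through unchanged. The selectivity needed is only exhaustive reaction at oxygen: C5–OH and C3'–OH are the sole O–H groups of 17, because O1 and O4 are locked in the dioxane ring, O4' and O5' in the acetonide and the second magnolol oxygen in the MOM ether. Each reacting hydroxyl carries one ortho ether oxygen and one ortho C–H, a guaiacol-like setting well within the scope of this coupling. Excess 21 and 4 Å sieves make up for boronic acid lost to protodeboronation, oxidation to the phenol and homocoupling.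

Step 16
Reactants: 24 acetonide MOM ether of magnolianin
Product: 26 magnolianin, via magnolianin acetonide 25 (not isolated)
Conditions: 3 M aq. HCl–THF (1:4), 50 °C, argon
Reagents that add atoms: none
Why: Aqueous acid hydrolysis cleaves the MOM acetal first and then the catechol ketal, while diaryl ethers and terminal alkenes are inert and the trans-dioxane is the thermodynamically preferred isomer should the benzylic C2–O1 bond open reversibly.

**Compound list**
1 | 3,4,5-trihydroxybenzaldehyde | O=Cc1cc(O)c(O)c(O)c1 | starting material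
2 | 7-hydroxy-2,2-dimethyl-1,3-benzodioxole-5-carbaldehyde | O=Cc1cc(O)c2OC(C)(C)Oc2c1 | intermediate
3 | 7-allyloxy-2,2-dimethyl-1,3-benzodioxole-5-carbaldehyde | O=Cc1cc(OCC=C)c2OC(C)(C)Oc2c1 | intermediate
4 | ethyl (E)-3-(7-allyloxy-2,2-dimethyl-1,3-benzodioxol-5-yl)acrylate | CCOC(=O)/C=C/c1cc(OCC=C)c2OC(C)(C)Oc2c1 | intermediate
5 | (E)-3-(7-allyloxy-2,2-dimethyl-1,3-benzodioxol-5-yl)prop-2-en-1-ol | OC/C=C/c1cc(OCC=C)c2OC(C)(C)Oc2c1 | intermediate
6 | [(2R,3R)-3-(7-allyloxy-2,2-dimethyl-1,3-benzodioxol-5-yl)oxiran-2-yl]methanol | OC[C@H]1O[C@@H]1c2cc(OCC=C)c3OC(C)(C)Oc3c2 | intermediate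
7 | magnolol | C=CCc1ccc(O)c(-c2cc(CC=C)ccc2O)c1 | starting material
8 | 5,5'-diallyl-2'-(methoxymethoxy)biphenyl-2-ol | C=CCc1ccc(O)c(-c2cc(CC=C)ccc2OCOC)c1 | intermediate
9 | (2R,3R)-glycidyl ether of 8 bearing the 7-allyloxy-2,2-dimethyl-1,3-benzodioxol-5-yl group at C3 | C=CCc1ccc(OC[C@H]2O[C@@H]2c3cc(OCC=C)c4OC(C)(C)Oc4c3)c(-c5cc(CC=C)ccc5OCOC)c1 | intermediate
10 | 4-allyl-2,6-dimethoxyphenol | C=CCc1cc(OC)c(O)c(OC)c1 | starting material
11 | 5-allylbenzene-1,2,3-triol | C=CCc1cc(O)c(O)c(O)c1 | intermediate
12 | 6-allyl-2-ethoxy-1,3-benzodioxol-4-ol (racemic at the orthoformate carbon) | CCOC1Oc2cc(CC=C)cc(O)c2O1 | intermediate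
13 | (1S,2R)-1-aryl-1-aryloxy-3-aryloxypropan-2-ol, orthoformate intact (epimers at the orthoformate carbon) | C=CCOc1cc(cc2OC(C)(C)Oc12)[C@H](Oc1cc(CC=C)cc2OC(OCC)Oc12)[C@H](O)COc1ccc(CC=C)cc1-c1cc(CC=C)ccc1OCOC | intermediate
14 | catechol 15 with a formyl group on its outer oxygen, (1S,2R) | C=CCOc1cc(cc2OC(C)(C)Oc12)[C@H](Oc1cc(CC=C)cc(OC=O)c1O)[C@H](O)COc1ccc(CC=C)cc1-c1cc(CC=C)ccc1OCOC | intermediate (not isolated)
15 | (1S,2R)-catechol alcohol | C=CCOc1cc(cc2OC(C)(C)Oc12)[C@H](Oc1cc(CC=C)cc(O)c1O)[C@H](O)COc1ccc(CC=C)cc1-c1cc(CC=C)ccc1OCOC | intermediate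
16 | (2S,3S)-trans-benzodioxane, C5–OH free, C3'–O-allyl | C=CCOc1cc([C@@H]2Oc3cc(CC=C)cc(O)c3O[C@H]2COc2ccc(CC=C)cc2-c2cc(CC=C)ccc2OCOC)cc2OC(C)(C)Oc12 | intermediate
17 | (2S,3S)-trans-benzodioxane core bis-phenol (4',5'-acetonide, magnolol MOM ether) | Oc1cc([C@@H]2Oc3cc(CC=C)cc(O)c3O[C@H]2COc2ccc(CC=C)cc2-c2cc(CC=C)ccc2OCOC)cc2OC(C)(C)Oc12 | intermediate
18 | 1-allyl-4-bromobenzene | C=CCc1ccc(Br)cc1 | starting material
19 | 4-allylphenylmagnesium bromide | C=CCc1ccc([Mg]Br)cc1 | intermediate (not isolated)
20 | dimethyl 4-allylphenylboronate | C=CCc1ccc(B(OC)OC)cc1 | intermediate (not isolated)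
21 | 4-allylphenylboronic acid | OB(O)c1ccc(CC=C)cc1 | intermediate
22 | 17 arylated at C5–O only, (2S,3S) | Oc1cc([C@@H]2Oc3cc(CC=C)cc(Oc4ccc(CC=C)cc4)c3O[C@H]2COc2ccc(CC=C)cc2-c2cc(CC=C)ccc2OCOC)cc2OC(C)(C)Oc12 | intermediate (not isolated)
23 | 17 arylated at C3'–O only, (2S,3S) | C=CCc1ccc(Oc2cc([C@@H]3Oc4cc(CC=C)cc(O)c4O[C@H]3COc3ccc(CC=C)cc3-c3cc(CC=C)ccc3OCOC)cc3OC(C)(C)Oc23)cc1 | intermediate (not isolated)
24 | acetonide MOM ether of magnolianin, (2S,3S) | C=CCc1ccc(Oc2cc([C@@H]3Oc4cc(CC=C)cc(Oc5ccc(CC=C)cc5)c4O[C@H]3COc3ccc(CC=C)cc3-c3cc(CC=C)ccc3OCOC)cc3OC(C)(C)Oc23)cc1 | intermediate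
25 | magnolianin 4',5'-acetonide, (2S,3S) | C=CCc1ccc(Oc2cc([C@@H]3Oc4cc(CC=C)cc(Oc5ccc(CC=C)cc5)c4O[C@H]3COc3ccc(CC=C)cc3-c3cc(CC=C)ccc3O)cc3OC(C)(C)Oc23)cc1 | intermediate (not isolated)
26 | magnolianin, (2S,3S) | C=CCc1ccc(Oc2cc([C@@H]3Oc4cc(CC=C)cc(Oc5ccc(CC=C)cc5)c4O[C@H]3COc3ccc(CC=C)cc3-c3cc(CC=C)ccc3O)cc(O)c2O)cc1 | target

Total step count: 16.
Longest linear sequence: 12 steps (1–5, 7, 10–13, 15, 16) from 3,4,5-trihydroxybenzaldehyde.

**Steps most likely to fail**

Step 10.
- The phenoxide may attack the non-benzylic epoxide carbon. The electron-rich benzylic C–O bond may also ionise in hot DMF, so that inversion is no longer clean.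
- The fallback sets out from 6 and 12 and comes back at 13. It reverses the order of the two ether formations.
- The free epoxy alcohol 6 is opened with 12 in aq. NaOH–dioxane at 70 °C. The neighbouring hydroxyl steers attack to the benzylic carbon, as known for 3-arylglycidols, and this gives the 1,2-diol F1.
- The primary hydroxyl is sulfonylated selectively (TsCl, Et3N, Bu2SnO cat., CH2Cl2) to the primary monotosylate F2.
- K2CO3 in DMF closes F2 to the terminal epoxide F3 without touching the C–O bond at the carbinol carbon. Phenol 8 opens F3 at the unhindered CH2 in the same flask to give 13.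

Step 15.
- The reaction may stall after the first arylation while the boronic acid is consumed by protodeboronation, oxidation and homocoupling.
- The fallback sets out from 17 and 19 and comes back at 24. It forms the same two O–C(aryl) bonds from an aryl halide instead of an aryl boron donor.
- Grignard reagent 19 is quenched with I2 to 1-allyl-4-iodobenzene F4.
- 17 is then coupled twice with F4 in an Ullmann-type etherification under monovalent copper catalysis (CuI, N,N-dimethylglycine, Cs2CO3, dioxane, 90 °C).

Step 5.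
- The acid-sensitive, electron-rich benzylic epoxide may be opened by the Lewis-acidic titanium alkoxide or during isolation.
- The fallback sets out from 5 and 8 and comes back at 9. The magnolol ether is made before the oxygen is installed.
- A Mitsunobu reaction of 5 with 8 (PPh3, DIAD, THF) gives the (E)-cinnamyl aryl ether F5.
- A Shi epoxidation follows (D-fructose-derived ketone, KHSO5, K2CO3, Bu4NHSO4, MeCN–CH2(OMe)2–aq. buffer at about pH 10.5, 0 °C). Its basic medium spares the epoxide.
- The dioxirane prefers the trans-disubstituted styrenyl alkene over the terminal allyl groups. This ketone enantiomer is the one that gives (R,R)-epoxides from trans-β-substituted styrenes.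

**Further compounds**
F1 | step 10 | (2R,3S)-3-(7-allyloxy-2,2-dimethyl-1,3-benzodioxol-5-yl)-3-[(6-allyl-2-ethoxy-1,3-benzodioxol-4-yl)oxy]propane-1,2-diol | C=CCOc1cc(cc2OC(C)(C)Oc12)[C@H](Oc1cc(CC=C)cc2OC(OCC)Oc12)[C@H](O)CO
F2 | step 10 | primary 4-toluenesulfonate of F1, (2R,3S) | C=CCOc1cc(cc2OC(C)(C)Oc12)[C@H](Oc1cc(CC=C)cc2OC(OCC)Oc12)[C@H](O)COS(=O)(=O)c1ccc(C)cc1
F3 | step 10 | (2R)-2-[(S)-(7-allyloxy-2,2-dimethyl-1,3-benzodioxol-5-yl)(6-allyl-2-ethoxy-1,3-benzodioxol-4-yloxy)methyl]oxirane | C=CCOc1cc(cc2OC(C)(C)Oc12)[C@H](Oc1cc(CC=C)cc2OC(OCC)Oc12)[C@H]1CO1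
F4 | step 15 | 1-allyl-4-iodobenzene | C=CCc1ccc(I)cc1
F5 | step 5 | (E)-3-(7-allyloxy-2,2-dimethyl-1,3-benzodioxol-5-yl)prop-2-enyl ether of 8 | C=CCc1ccc(OC/C=C/c2cc(OCC=C)c3OC(C)(C)Oc3c2)c(-c2cc(CC=C)ccc2OCOC)c1
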